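Assumption: the target has no stereocentre and is achiral, so there is no enantiomer to control; the SMILES is taken as the full structural definition.

**Retrosynthetic overview**
- C3–CH2 bond: Mannich aminomethylation of 2,5,6-tribromo-1-methylindole with preformed dimethylmethyleneiminium iodide, as the last step.
- N–CH3 by alkylation of 2,5,6-tribromoindole; C2–Br by C2-lithiation/bromination of N-phenylsulfonyl-5,6-dibromoindole, then removal of the sulfonyl group.
- 5,6-Dibromoindole from methyl indole-3-carboxylate: ester-directed 5,6-dibromination, then hydrolysis/decarboxylation.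
- No ring is formed: both rings of the indole come intact from the starting material.

**Route**

Step 1
Reactants: 1 methyl 1H-indole-3-carboxylate; 2 bromine
Product: 3 methyl 5,6-dibromo-1H-indole-3-carboxylate
Conditions: Br2 (2.3 equiv), AcOH, rt, 48 h; aq. Na2S2O3
Reagents that add atoms: bromine (2), BrBr
Why: Electrophilic aromatic bromination; the 3-ester deactivates the pyrrole ring (C2 is the beta carbon of a vinylogous carbamate), so both bromines enter the benzo ring at C5 and C6.

Step 2
Reactants: 3 methyl 5,6-dibromo-1H-indole-3-carboxylate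
Product: 5 5,6-dibromo-1H-indole, via sodium 5,6-dibromo-1H-indole-3-carboxylate 4 (not isolated)
Conditions: NaOH (4 equiv), MeOH/H2O 1:1, 150 °C (sealed tube or microwave), 1 h
Reagents that add atoms: none
Why: Saponification followed by protodecarboxylation of the indole-3-carboxylate (C3 protonation, loss of CO2); aryl bromides are inert to hot hydroxide.

Step 3
Reactants: 5 5,6-dibromo-1H-indole; 6 benzenesulfonyl chloride
Product: 8 5,6-dibromo-1-(phenylsulfonyl)-1H-indole, via sodium 5,6-dibromoindol-1-ide 7 (not isolated)
Conditions: NaH (1.2 equiv), DMF, 0 °C; then PhSO2Cl (1.2 equiv), 0 °C → rt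
Reagents that add atoms: benzenesulfonyl chloride (6), O=S(=O)(Cl)c1ccccc1
Why: N-sulfonylation of the indolide anion; the sulfonyl group acidifies and directs metalation to C2-H in the next step.

Step 4
Reactants: 8 5,6-dibromo-1-(phenylsulfonyl)-1H-indole; 9 1,2-dibromo-1,1,2,2-tetrachloroethane
Product: 11 2,5,6-tribromo-1-(phenylsulfonyl)-1H-indole, via 5,6-dibromo-2-lithio-1-(phenylsulfonyl)-1H-indole 10 (not isolated)
Conditions: LiN(iPr)2 (1.2 equiv), THF, −78 °C, 1 h; then BrCl2C–CCl2Br (1.3 equiv), −78 °C → rt
Reagents that add atoms: 1,2-dibromo-1,1,2,2-tetrachloroethane (9), BrC(Cl)(Cl)C(Cl)(Cl)Br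
Why: Directed deprotonation at C2 by a non-nucleophilic amide base (no halogen–lithium exchange at −78 °C), then electrophilic bromination of the 2-lithioindole.

Step 5
Reactants: 11 2,5,6-tribromo-1-(phenylsulfonyl)-1H-indole
Product: 12 2,5,6-tribromo-1H-indole
Conditions: NaOH (aq. 2 M, 3 equiv), THF/MeOH, 40 °C; aq. NH4Cl; keep cold and dark, use at once
Reagents that add atoms: none
Why: Hydroxide cleaves the N–S bond (sulfonamide hydrolysis), helped by the electron-poor tribromoindolide leaving group; the C–Br bonds are not activated for substitution.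

Step 6
Reactants: 12 2,5,6-tribromo-1H-indole; 13 iodomethane
Product: 15 2,5,6-tribromo-1-methyl-1H-indole, via sodium 2,5,6-tribromoindol-1-ide 14 (not isolated)
Conditions: NaH (1.2 equiv), DMF, 0 °C; then MeI (1.5 equiv), 0 °C → rt
Reagents that add atoms: iodomethane (13), CI
Why: SN2 N-alkylation of the indolide anion; it is done before the amine is introduced so that no quaternary ammonium salt can form.

Step 7
Reactants: 15 2,5,6-tribromo-1-methyl-1H-indole; 16 N,N-dimethylmethyleneiminium iodide (Eschenmoser's salt)
Product: 18 2,5,6-tribromo-1-methylgramine, via 2,5,6-tribromo-1-methylgramine hydroiodide 17 (not isolated)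
Conditions: CH2=NMe2+ I− (2 equiv), MeCN, 60–80 °C; then aq. NaOH, CH2Cl2 extraction
Reagents that add atoms: N,N-dimethylmethyleneiminium iodide (16), C=[N+](C)C.[I-]
Why: Intermolecular Mannich aminomethylation; the preformed iminium ion attacks C3, the only free enamine-type position of the N-methylindole, and heating plus excess iminium compensates for the deactivating bromines.

**Compound list**
1 | methyl 1H-indole-3-carboxylate | COC(=O)c1c[nH]c2ccccc12 | starting material
2 | bromine | BrBr | starting material
3 | methyl 5,6-dibromo-1H-indole-3-carboxylate | COC(=O)c1c[nH]c2cc(Br)c(Br)cc12 | intermediate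
4 | sodium 5,6-dibromo-1H-indole-3-carboxylate | [Na+].[O-]C(=O)c1c[nH]c2cc(Br)c(Br)cc12 | intermediate
5 | 5,6-dibromo-1H-indole | Brc1cc2cc[nH]c2cc1Br | intermediate
6 | benzenesulfonyl chloride | O=S(=O)(Cl)c1ccccc1 | starting material
7 | sodium 5,6-dibromoindol-1-ide | [Na+].Brc1cc2cc[n-]c2cc1Br | intermediate
8 | 5,6-dibromo-1-(phenylsulfonyl)-1H-indole | O=S(=O)(c1ccccc1)n1ccc2cc(Br)c(Br)cc21 | intermediate
9 | 1,2-dibromo-1,1,2,2-tetrachloroethane | BrC(Cl)(Cl)C(Cl)(Cl)Br | starting material
10 | 5,6-dibromo-2-lithio-1-(phenylsulfonyl)-1H-indole | [Li]c1cc2cc(Br)c(Br)cc2n1S(=O)(=O)c1ccccc1 | intermediate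
11 | 2,5,6-tribromo-1-(phenylsulfonyl)-1H-indole | O=S(=O)(c1ccccc1)n1c(Br)cc2cc(Br)c(Br)cc21 | intermediate
12 | 2,5,6-tribromo-1H-indole | Brc1cc2cc(Br)c(Br)cc2[nH]1 | intermediate
13 | iodomethane | CI | starting material
14 | sodium 2,5,6-tribromoindol-1-ide | [Na+].Brc1cc2cc(Br)c(Br)cc2[n-]1 | intermediate
15 | 2,5,6-tribromo-1-methyl-1H-indole | Cn1c(Br)cc2cc(Br)c(Br)cc21 | intermediate
16 | N,N-dimethylmethyleneiminium iodide (Eschenmoser's salt) | C=[N+](C)C.[I-] | starting material
17 | 2,5,6-tribromo-1-methylgramine hydroiodide | C[NH+](C)Cc1c(Br)n(C)c2cc(Br)c(Br)cc12.[I-] | intermediate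
18 | 2,5,6-tribromo-1-methylgramine | CN(C)Cc1c(Br)n(C)c2cc(Br)c(Br)cc12 | target

**Totals and risks**
Total step count: 7. Longest linear sequence: 7 steps (from 1).

The three steps most likely to fail:

Step 4 (C2 lithiation/bromination next to two aryl bromides; competing ortho-metalation or halogen migration). The fallback sets out from 5 and comes back at 12, replacing steps 3 to 5. Compound 5 is oxidised with pyridinium tribromide in t-BuOH/H2O at rt to 3,3,5,6-tetrabromoindolin-2-one F1. The two C3 bromines are removed with Zn dust in AcOH at rt, which leaves aryl bromides alone, to give 5,6-dibromoindolin-2-one F2. The lactam is then converted to the 2-bromoindole 12 with POBr3 and imidazole in refluxing 1,2-dichloroethane. No organolithium is needed.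

Step 5 (basic desulfonylation giving a sensitive N–H 2-bromoindole). The fallback sets out from 5 and comes back at 12, using a nitrogen group that leaves on heating without base or nucleophile. Compound 5 is treated with Boc2O and DMAP in MeCN to give tert-butyl 5,6-dibromo-1H-indole-1-carboxylate F3. LiN(iPr)2 in THF at −78 °C gives tert-butyl 5,6-dibromo-2-lithio-1H-indole-1-carboxylate F4, which is not isolated and is quenched with 9 to give tert-butyl 2,5,6-tribromo-1H-indole-1-carboxylate F5. Thermolysis of the carbamate (2,2,2-trifluoroethanol, 150 °C, or neat at 170 °C) delivers 12.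

Step 7 (Mannich reaction on an indole deactivated by three bromines; slow reaction or bis-indolylmethane formation on prolonged heating). The fallback sets out from 5 and comes back at 18; it keeps the Mannich bond formation but runs it on a more nucleophilic indole. Compound 5 is deprotonated with NaH in DMF (through 7) and methylated with 13 to give 5,6-dibromo-1-methyl-1H-indole F6. Reaction with 16 in MeCN at rt gives 5,6-dibromo-1-methylgramine hydroiodide F7, which aq. NaOH converts to 5,6-dibromo-1-methylgramine F8. C2 bromination with NBS in AcOH at 0 °C to rt then gives 18; the solvent keeps the amine protonated, which suppresses N-oxidation and loss of the side chain, and the bromine reaches C2 by 3-bromoindolenine formation and 1,2-shift.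

**Further compounds**
F1 | step 4 | 3,3,5,6-tetrabromoindolin-2-one | O=C1Nc2cc(Br)c(Br)cc2C1(Br)Br
F2 | step 4 | 5,6-dibromoindolin-2-one | O=C1Cc2cc(Br)c(Br)cc2N1
F3 | step 5 | tert-butyl 5,6-dibromo-1H-indole-1-carboxylate | CC(C)(C)OC(=O)n1ccc2cc(Br)c(Br)cc21
F4 | step 5 | tert-butyl 5,6-dibromo-2-lithio-1H-indole-1-carboxylate | CC(C)(C)OC(=O)n1c([Li])cc2cc(Br)c(Br)cc21
F5 | step 5 | tert-butyl 2,5,6-tribromo-1H-indole-1-carboxylate | CC(C)(C)OC(=O)n1c(Br)cc2cc(Br)c(Br)cc21
F6 | step 7 | 5,6-dibromo-1-methyl-1H-indole | Cn1ccc2cc(Br)c(Br)cc21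
F7 | step 7 | 5,6-dibromo-1-methylgramine hydroiodide | C[NH+](C)Cc1cn(C)c2cc(Br)c(Br)cc12.[I-]
F8 | step 7 | 5,6-dibromo-1-methylgramine | CN(C)Cc1cn(C)c2cc(Br)c(Br)cc12
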